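**Assumption:** the target is taken in the drawn 4-enol tautomer with chroman numbering (O1, C2–C4, C4a, C5–C8, C8a); its centres are 2R, 3S, 6S, side-chain C2 R and benzylic R. Lactol (hemiacetal) carbons are carried as anomeric mixtures and left unspecified in the SMILES. Compounds 1, 2, 5, 6, 17 and 20 are taken as commercial.

**Retrosynthetic overview**
1. The last C–C bond is C6–prenyl: a catalyst-controlled dearomative prenylation of a fully substituted aromatic chromanone sets the quaternary centre; aldehyde oxidation then reveals the acid.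
2. The C8 arm comes from iminium-catalysed Friedel–Crafts addition of the free C8–H to cinnamaldehyde (benzylic centre), held as a lactol on O7.
3. The C6 arm is not attached as a C11 halide: a one-carbon Mannich handle becomes an o-quinone methide that alkylates the chiral enamine of 5-methylhex-5-enal (side-chain centre), followed by Wittig isopropylidenation.
4. The cis-2,3-dimethylchromanone comes from quinine-catalysed oxa-Michael closure of tigloylphloroglucinol (phloroglucinol + tigloyl chloride).
5. Ring order: benzene ring (phloroglucinol) → dihydropyranone ring → two transient lactol rings (both reopened) → dearomatization of the carbocycle last.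

**Route**

Step 1
Reactants: 1 2-(2-bromoethyl)-1,3-dioxolane; 2 (2-methylallyl)magnesium chloride
Product: 3 2-(4-methylpent-4-enyl)-1,3-dioxolane
Conditions: CuI (5 mol%), THF, −20 °C to rt
Reagents that add atoms: none
Why: Copper-catalysed sp3–sp3 cross-coupling (Kochi type) of an allylic Grignard reagent with a primary bromide, the dioxolane masking the aldehyde; no stereocentre is formed.

Step 2
Reactants: 3 2-(4-methylpent-4-enyl)-1,3-dioxolane
Product: 4 5-methylhex-5-enal
Conditions: 1 M HCl, THF, rt
Reagents that add atoms: water, O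
Why: Acid-catalysed acetal hydrolysis, mild enough to leave the 1,1-disubstituted alkene untouched.

Step 3
Reactants: 5 phloroglucinol; 6 tigloyl chloride [(E)-2-methylbut-2-enoyl chloride]
Product: 7 (E)-2-methyl-1-(2,4,6-trihydroxyphenyl)but-2-en-1-one
Conditions: AlCl3 (3 equiv), PhNO2, 0 °C to rt; cold 1 M HCl quench
Reagents that add atoms: none
Why: Friedel–Crafts C-acylation of the electron-rich triphenol under acidic conditions stops at the open tigloyl ketone because ring closure needs a base; the substrate is symmetric, so there is no regiochemical issue and no stereocentre.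

Step 4
Reactants: 7 (E)-2-methyl-1-(2,4,6-trihydroxyphenyl)but-2-en-1-one
Product: 8 (2R,3S)-5,7-dihydroxy-2,3-dimethylchroman-4-one (cis)
Conditions: (−)-quinine (C20H24N2O2, 20 mol%), PhCl, 15 °C
Reagents that add atoms: none
Why: Quinine-catalysed enantioselective intramolecular oxa-Michael addition, in which the chiral base delivers either (equivalent) ortho-phenoxide to one face of the enone to set C2 as R and kinetic protonation anti to the new C2 methyl sets C3 as S (cis), the weak amine base leaving the kinetic cis product unepimerised.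

Step 5
Reactants: 8 (2R,3S)-5,7-dihydroxy-2,3-dimethylchroman-4-one
Product: 9 (2R,3S)-5-hydroxy-2,3-dimethyl-7-(triisopropylsilyloxy)chroman-4-one
Conditions: i-Pr3SiCl (1.05 equiv), imidazole, DMF, 0 °C
Reagents that add atoms: chlorotriisopropylsilane, CC(C)[Si](Cl)(C(C)C)C(C)C
Why: Selective O-silylation of the free 7-OH, the 5-OH being locked in a hydrogen bond to the C4 carbonyl; imidazole is too weak a base to epimerise C3.

Step 6
Reactants: 9 (2R,3S)-5-hydroxy-2,3-dimethyl-7-(triisopropylsilyloxy)chroman-4-one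
Product: 11 {[(2R,3S)-5-hydroxy-2,3-dimethyl-4-oxo-7-(triisopropylsilyloxy)chroman-6-yl]methyl}trimethylammonium iodide, via Mannich base 10 (not isolated)
Conditions: Me2N=CH2+ I− (1.05 equiv), CH2Cl2, 0 °C to rt; aq. NaHCO3 wash; then MeI (5 equiv), MeCN, rt
Reagents that add atoms: N,N-dimethylmethyleneiminium iodide (Eschenmoser's salt), C=[N+](C)C.[I-]; iodomethane, CI
Why: Mannich aminomethylation with a preformed iminium salt enters ortho to the only free phenol (C6, not C8), as in electrophilic substitutions of 5-hydroxy-7-alkoxychromanones, and Menshutkin N-methylation then turns the amine into a leaving group.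

Step 7
Reactants: 11 {[(2R,3S)-5-hydroxy-2,3-dimethyl-4-oxo-7-(triisopropylsilyloxy)chroman-6-yl]methyl}trimethylammonium iodide; 4 5-methylhex-5-enal (3 equiv)
Product: 14 5-O/6-C-fused lactol of 13 [ring O5–CH(OH)–CH(3-methylbut-3-enyl)–CH2–C6; side-chain centre R; anomeric mixture], via o-quinone methide 12 (not isolated), via hydroxy aldehyde 13 (not isolated)
Conditions: (S)-2-[diphenyl(trimethylsilyloxy)methyl]pyrrolidine (20 mol%), NaHCO3 (1.5 equiv), CH2Cl2/H2O, 0 °C to rt
Reagents that add atoms: none
Why: Base expels NMe3 to give o-quinone methide 12, which is trapped at its CH2 by the E-enamine of 4 (enamine organocatalysis, formal [4+2]) on the face away from the diphenyl(silyloxy)methyl group, setting the side-chain centre as R in the sense known for enamine Michael additions with this catalyst antipode; hydrolysis and closure onto O5 give the lactol.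

Step 8
Reactants: 14 5-O/6-C-fused lactol of 13
Product: 15 (2R,3S)-5-hydroxy-2,3-dimethyl-6-[(2R)-5-methyl-2-(2-methylprop-1-enyl)hex-5-enyl]-7-(triisopropylsilyloxy)chroman-4-one
Conditions: i-PrPPh3I (3 equiv), n-BuLi (3 equiv), THF, −78 to 0 °C
Reagents that add atoms: isopropyltriphenylphosphonium iodide, CC(C)[P+](c1ccccc1)(c1ccccc1)c1ccccc1.[I-]
Why: Wittig olefination of the ring-opened lactol with the non-stabilised isopropylidene ylide at low temperature installs the 2-methylprop-1-enyl group without touching the adjacent centre, the phenoxide-deactivated hindered C4 ketone being inert.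

Step 9
Reactants: 15 (2R,3S)-5-hydroxy-2,3-dimethyl-6-[(2R)-5-methyl-2-(2-methylprop-1-enyl)hex-5-enyl]-7-(triisopropylsilyloxy)chroman-4-one
Product: 16 (2R,3S)-5,7-dihydroxy-2,3-dimethyl-6-[(2R)-5-methyl-2-(2-methylprop-1-enyl)hex-5-enyl]chroman-4-one
Conditions: Bu4NF (1.1 equiv), AcOH (1.1 equiv), THF, 0 °C
Reagents that add atoms: none
Why: Fluoride cleavage of the aryl silyl ether, buffered with acetic acid so the cis-chromanone never sees free base.

Step 10
Reactants: 16 (2R,3S)-5,7-dihydroxy-2,3-dimethyl-6-[(2R)-5-methyl-2-(2-methylprop-1-enyl)hex-5-enyl]chroman-4-one; 17 (E)-cinnamaldehyde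
Product: 19 7-O/8-C-fused lactol of 18 [ring O7–CH(OH)–CH2–CH(Ph)–C8; benzylic centre R; anomeric mixture], via open-chain aldehyde 18 (not isolated)
Conditions: (R)-2-[diphenyl(trimethylsilyloxy)methyl]pyrrolidine (20 mol%), PhCO2H (20 mol%), toluene, rt
Reagents that add atoms: none
Why: Iminium-ion organocatalysis (Friedel–Crafts-type conjugate addition of a hydroxyarene to an enal, then hemiacetal formation), in which C8 is the only unsubstituted ring carbon and the (R)-catalyst blocks one face of the E-iminium so the arene adds anti to the bulky group to give the R benzylic centre, the sense seen for malonate and nitroalkane additions to cinnamaldehyde.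

Step 11
Reactants: 19 7-O/8-C-fused lactol of 18; 20 prenyl acetate (3-methylbut-2-enyl acetate, 1.1 equiv)
Product: 21 (3R)-3-{(2R,3S,6S)-4-hydroxy-2,3-dimethyl-6-(3-methylbut-2-enyl)-6-[(2R)-5-methyl-2-(2-methylprop-1-enyl)hex-5-enyl]-5,7-dioxo-3,5,6,7-tetrahydro-2H-chromen-8-yl}-3-phenylpropanal (in equilibrium with its 7-O-hemiacetal)
Conditions: Pd2(dba)3 (tris(dibenzylideneacetone)dipalladium, 2.5 mol%), (1R,2R)-N,N'-bis[2-(diphenylphosphino)benzoyl]cyclohexane-1,2-diamine (7.5 mol%), Et3N (1.2 equiv), CH2Cl2, 0 °C to rt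
Reagents that add atoms: none
Why: Proposed new method: zerovalent palladium ionises prenyl acetate to a π-prenyl complex whose O-alkylation of the phenoxides is reversible, whereas attack of C6 on the unhindered CH2 terminus is irreversible because the dearomatized product is an acidic vinylogous acid (C8 is shielded by its secondary benzylic substituent), and the chiral pocket of the diphosphine selects the face of the planar phenoxide to set C6 as S; the ligand antipode is confirmed on the first run, the (1S,2S) ligand being used if the facial sense is reversed; the closest known reactions are palladium-catalysed asymmetric allylic dearomatization of 1,3-disubstituted 2-naphthols and enantioselective alkylative dearomatization of acylphloroglucinols.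

Step 12
Reactants: 21 (3R)-3-{(2R,3S,6S)-4-hydroxy-2,3-dimethyl-6-(3-methylbut-2-enyl)-6-[(2R)-5-methyl-2-(2-methylprop-1-enyl)hex-5-enyl]-5,7-dioxo-3,5,6,7-tetrahydro-2H-chromen-8-yl}-3-phenylpropanal
Product: 22 (3R)-3-{(2R,3S,6S)-4-hydroxy-2,3-dimethyl-6-(3-methylbut-2-enyl)-6-[(2R)-5-methyl-2-(2-methylprop-1-enyl)hex-5-enyl]-5,7-dioxo-3,5,6,7-tetrahydro-2H-chromen-8-yl}-3-phenylpropanoic acid (CNP0155375.4)
Conditions: NaClO2 (3 equiv), NaH2PO4 (3 equiv), 2-methyl-2-butene (30 equiv), t-BuOH/H2O, 0 °C to rt
Reagents that add atoms: sodium chlorite, [Na+].[O-]Cl=O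
Why: Pinnick oxidation of the aldehyde (in equilibrium with its hemiacetal) to the acid at pH 3–4, with 2-methyl-2-butene scavenging HOCl so that the three alkenes and the enol survive; no stereocentre is touched and no base is present to epimerise C3.

**Compound list**

1 | 2-(2-bromoethyl)-1,3-dioxolane | BrCCC1OCCO1 | starting material
2 | (2-methylallyl)magnesium chloride | C=C(C)C[Mg]Cl | starting material
3 | 2-(4-methylpent-4-enyl)-1,3-dioxolane | C=C(C)CCCC1OCCO1 | intermediate
4 | 5-methylhex-5-enal | C=C(C)CCCC=O | intermediate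
5 | phloroglucinol (benzene-1,3,5-triol) | Oc1cc(O)cc(O)c1 | starting material
6 | tigloyl chloride, (E)-2-methylbut-2-enoyl chloride | C/C=C(\C)C(=O)Cl | starting material
7 | (E)-2-methyl-1-(2,4,6-trihydroxyphenyl)but-2-en-1-one | C/C=C(\C)C(=O)c1c(O)cc(O)cc1O | intermediate
8 | (2R,3S)-5,7-dihydroxy-2,3-dimethylchroman-4-one (cis) | C[C@H]1Oc2cc(O)cc(O)c2C(=O)[C@H]1C | intermediate
9 | (2R,3S)-5-hydroxy-2,3-dimethyl-7-(triisopropylsilyloxy)chroman-4-one | C[C@H]1Oc2cc(O[Si](C(C)C)(C(C)C)C(C)C)cc(O)c2C(=O)[C@H]1C | intermediate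
10 | (2R,3S)-6-[(dimethylamino)methyl]-5-hydroxy-2,3-dimethyl-7-(triisopropylsilyloxy)chroman-4-one (Mannich base) | C[C@H]1Oc2cc(O[Si](C(C)C)(C(C)C)C(C)C)c(CN(C)C)c(O)c2C(=O)[C@H]1C | intermediate (not isolated)
11 | {[(2R,3S)-5-hydroxy-2,3-dimethyl-4-oxo-7-(triisopropylsilyloxy)chroman-6-yl]methyl}trimethylammonium iodide | C[C@H]1Oc2cc(O[Si](C(C)C)(C(C)C)C(C)C)c(C[N+](C)(C)C)c(O)c2C(=O)[C@H]1C.[I-] | intermediate
12 | (2R,3S)-2,3-dimethyl-6-methylidene-7-(triisopropylsilyloxy)-2,3-dihydrochromene-4,5(6H)-dione (o-quinone methide) | C[C@H]1OC2=C(C(=O)[C@H]1C)C(=O)C(=C)C(O[Si](C(C)C)(C(C)C)C(C)C)=C2 | intermediate (not isolated)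
13 | (2R)-2-{[(2R,3S)-5-hydroxy-2,3-dimethyl-4-oxo-7-(triisopropylsilyloxy)chroman-6-yl]methyl}-5-methylhex-5-enal | C[C@H]1Oc2cc(O[Si](C(C)C)(C(C)C)C(C)C)c(C[C@H](C=O)CCC(C)=C)c(O)c2C(=O)[C@H]1C | intermediate (not isolated)
14 | cyclic hemiacetal of 13 onto O5: new ring O5–CH(OH)–CH(3-methylbut-3-enyl)–CH2–C6, side-chain centre R, anomeric mixture, 7-OTIPS retained | C[C@H]1Oc2cc(O[Si](C(C)C)(C(C)C)C(C)C)c3C[C@@H](CCC(C)=C)C(O)Oc3c2C(=O)[C@H]1C | intermediate
15 | (2R,3S)-5-hydroxy-2,3-dimethyl-6-[(2R)-5-methyl-2-(2-methylprop-1-enyl)hex-5-enyl]-7-(triisopropylsilyloxy)chroman-4-one | C[C@H]1Oc2cc(O[Si](C(C)C)(C(C)C)C(C)C)c(C[C@H](C=C(C)C)CCC(C)=C)c(O)c2C(=O)[C@H]1C | intermediate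
16 | (2R,3S)-5,7-dihydroxy-2,3-dimethyl-6-[(2R)-5-methyl-2-(2-methylprop-1-enyl)hex-5-enyl]chroman-4-one | C[C@H]1Oc2cc(O)c(C[C@H](C=C(C)C)CCC(C)=C)c(O)c2C(=O)[C@H]1C | intermediate
17 | (E)-cinnamaldehyde | O=C/C=C/c1ccccc1 | starting material
18 | (3R)-3-{(2R,3S)-5,7-dihydroxy-2,3-dimethyl-6-[(2R)-5-methyl-2-(2-methylprop-1-enyl)hex-5-enyl]-4-oxochroman-8-yl}-3-phenylpropanal | C[C@H]1Oc2c([C@@H](c3ccccc3)CC=O)c(O)c(C[C@H](C=C(C)C)CCC(C)=C)c(O)c2C(=O)[C@H]1C | intermediate (not isolated)
19 | cyclic hemiacetal of 18 onto O7: new ring O7–CH(OH)–CH2–CH(Ph)–C8, benzylic centre R, anomeric mixture | C[C@H]1Oc2c3[C@@H](c4ccccc4)CC(O)Oc3c(C[C@H](C=C(C)C)CCC(C)=C)c(O)c2C(=O)[C@H]1C | intermediate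
20 | prenyl acetate (3-methylbut-2-enyl acetate) | CC(=O)OCC=C(C)C | starting material
21 | (3R)-3-{(2R,3S,6S)-4-hydroxy-2,3-dimethyl-6-(3-methylbut-2-enyl)-6-[(2R)-5-methyl-2-(2-methylprop-1-enyl)hex-5-enyl]-5,7-dioxo-3,5,6,7-tetrahydro-2H-chromen-8-yl}-3-phenylpropanal (open tautomer drawn; equilibrates with its 7-O-hemiacetal) | C=C(C)CC[C@@H](C=C(C)C)C[C@@]1(CC=C(C)C)C(=O)C2=C(O)[C@@H](C)[C@@H](C)OC2=C([C@H](CC=O)c2ccccc2)C1=O | intermediate
22 | (3R)-3-{(2R,3S,6S)-4-hydroxy-2,3-dimethyl-6-(3-methylbut-2-enyl)-6-[(2R)-5-methyl-2-(2-methylprop-1-enyl)hex-5-enyl]-5,7-dioxo-3,5,6,7-tetrahydro-2H-chromen-8-yl}-3-phenylpropanoic acid | C=C(C)CC[C@@H](C=C(C)C)C[C@@]1(CC=C(C)C)C(=O)C2=C(O)[C@@H](C)[C@@H](C)OC2=C([C@H](CC(=O)O)c2ccccc2)C1=O | target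

**Step count and risk**

Total steps: 12. Longest linear sequence: 10 (steps 3–12 from phloroglucinol); the aldehyde branch (steps 1–2) joins at step 7.

The three steps most likely to fail, with fallbacks:

Step 11 (face-selective dearomative prenylation, the key step). If the palladium catalyst gives poor C- versus O-selectivity or poor facial control, the fallback leaves π-allyl chemistry for chiral ion-pair (phase-transfer) alkylative dearomatization. Lactol 19 is treated with prenyl bromide, N-(9-anthracenylmethyl)cinchonidinium bromide (10 mol%) and solid CsOH·H2O in CH2Cl2 at −50 °C. The chiral ammonium cation pairs with the ring-opened phenoxide and steers the SN2 alkylation at C6, the mode known for enantioselective alkylative dearomatization of acylphloroglucinols; the pseudo-enantiomeric cinchoninium salt addresses the other face. This fallback sets out from 19, comes back to the route at 21 and makes no further compound (none, F0).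

Step 7 (enamine capture of an unsubstituted o-quinone methide). If the quinone methide oligomerises faster than the catalytic enamine traps it, or the selectivity is low, the fallback replaces catalyst control by a covalent auxiliary. Aldehyde 4 is condensed with (R)-1-amino-2-(methoxymethyl)pyrrolidine to give the hydrazone (E)-N-[(2R)-2-(methoxymethyl)pyrrolidin-1-yl]-5-methylhex-5-en-1-imine F1. F1 is deprotonated with LiN(i-Pr)2 in THF at −78 °C, and 2.2 equivalents of the aza-enolate are added to 11 at −100 °C. The first equivalent unmasks quinone methide 12; the second adds to its CH2 carbon from the face away from the lithium-chelated methoxymethyl arm. This gives (2R,3S)-5-hydroxy-6-[(2R)-2-{(E)-[(2R)-2-(methoxymethyl)pyrrolidin-1-yl]iminomethyl}-5-methylhex-5-enyl]-2,3-dimethyl-7-(triisopropylsilyloxy)chroman-4-one F2. Cleavage with aqueous oxalic acid/Et2O releases hydroxy aldehyde 13, which closes to lactol 14. This fallback sets out from 4 and 11 and comes back to the route at 14.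

Step 4 (quinine-catalysed oxa-Michael closure on a new, very electron-rich substrate). If an uncatalysed background cyclisation erodes the ee or the cis:trans ratio, the fallback sets both ring centres by hydrogenation instead. Ketone 7 is cyclised and dehydrogenated (I2 10 mol%, DMSO, 110 °C) to 5,7-dihydroxy-2,3-dimethyl-4H-chromen-4-one F3. F3 is hydrogenated at C2=C3 with [Rh(cod)Cl]2 and a chiral ferrocenyl bisphosphine–thiourea ligand under H2 (50 bar). Syn delivery of H2 fixes the cis relationship and the ligand fixes the absolute sense, giving 8. This fallback sets out from 7 and comes back to the route at 8.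

**Further compounds**

F0 | step 11 | none | none
F1 | step 7 | (E)-N-[(2R)-2-(methoxymethyl)pyrrolidin-1-yl]-5-methylhex-5-en-1-imine | COC[C@H]1CCCN1/N=C/CCCC(C)=C
F2 | step 7 | (2R,3S)-5-hydroxy-6-[(2R)-2-{(E)-[(2R)-2-(methoxymethyl)pyrrolidin-1-yl]iminomethyl}-5-methylhex-5-enyl]-2,3-dimethyl-7-(triisopropylsilyloxy)chroman-4-one | COC[C@H]1CCCN1/N=C/[C@H](CCC(C)=C)Cc1c(O)c2C(=O)[C@@H](C)[C@@H](C)Oc2cc1O[Si](C(C)C)(C(C)C)C(C)C
F3 | step 4 | 5,7-dihydroxy-2,3-dimethyl-4H-chromen-4-one | Cc1oc2cc(O)cc(O)c2c(=O)c1C
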